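## Retrosynthetic overview

1. Target ⇒ the C4 benzylic cation of (+)-leucorobinetinidin plus (+)-gallocatechin, which is bought and brings rings D, E and F with both of its stereocentres. This interflavan C4–C8 bond is made last, and C4 is set under control of C3.
2. Leucorobinetinidin ⇒ (+)-dihydrorobinetin (C4 ketone) ⇒ its tetra-O-benzyl ether.
3. Key disconnection: the O1–C2 bond of ring C, together with the C3–O bond. The trans-dihydroflavonol ⇒ the (αR,βS)-epoxide of a free 2'-hydroxychalcone ⇒ E-chalcone + H2O2, in one catalytic asymmetric epoxidation/cyclo-etherification that sets C2 and C3.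
4. Chalcone ⇒ Claisen–Schmidt union of the ring A acetophenone and the ring B aldehyde, both bought as benzyl ethers.
5. Ring order: rings A and B are bought; ring C is closed by C–O bond formation; rings D, E and F are bought; the two flavan units are joined last.

Assumption: (+)-gallocatechin (2R,3S) and the two benzyl-protected aromatic building blocks are bought as catalogue compounds.
Assumption: the ligand written in step 2 is PiPr2, the N,N'-dioxide of 1,3-bis[2-(2,6-diisopropylphenylcarbamoyl)piperidin-1-yl]propane; its sense of induction on this substrate is not known, so whichever enantiomer (from D- or L-pipecolic acid) delivers epoxide 4 is used.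

## Route

Step 1
Reactants: 1 1-[4-(benzyloxy)-2-hydroxyphenyl]ethan-1-one; 2 3,4,5-tris(benzyloxy)benzaldehyde
Product: 3 (E)-1-[4-(benzyloxy)-2-hydroxyphenyl]-3-[3,4,5-tris(benzyloxy)phenyl]prop-2-en-1-one
Conditions: KOH (50% aq, 10 equiv), EtOH/THF (3:1), rt, 36 h; then 1 M HCl to pH 4
Reagents that add atoms: none
Why: Claisen–Schmidt (crossed aldol) condensation, in which the methyl ketone enolate adds to the non-enolisable aldehyde and E1cB dehydration gives the conjugated E-enone, while the 2'-phenoxide chalcone does not close to the flavanone in strong base; no stereocentre is formed.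

Step 2
Reactants: 3 (E)-1-[4-(benzyloxy)-2-hydroxyphenyl]-3-[3,4,5-tris(benzyloxy)phenyl]prop-2-en-1-one
Product: 5 (2R,3R)-7-(benzyloxy)-3-hydroxy-2-[3,4,5-tris(benzyloxy)phenyl]chroman-4-one (tetra-O-benzyl-dihydrorobinetin), via epoxyketone 4 (not isolated)
Conditions: Sc(OTf)3 (10 mol%), N,N'-dioxide PiPr2 (10 mol%, enantiomer giving the (αR,βS)-epoxide), 30% aq H2O2 (1.2 equiv), THF, 0 to 30 °C, 24 h; then 40 °C, 6 h
Reagents that add atoms: hydrogen peroxide, OO
Why: Proposed new method: the 2'-phenol/carbonyl pair of 3 chelates the chiral scandium N,N'-dioxide complex, which also activates H2O2, so hydroperoxide adds to one face of Cβ and the scandium enolate closes the trans (αR,βS)-epoxide 4 (Weitz–Scheffer epoxidation, trans from the E-alkene); the same Lewis acid then binds the carbonyl/epoxide oxygen pair and the ortho phenol opens the oxirane at the benzylic Cβ in a 6-endo SN2 step, which forms the O1–C2 bond and ring C with inversion at Cβ and retention at Cα and so gives the 2,3-trans (2R,3R) product; the closest known reaction types are the chiral N,N'-dioxide/Sc(OTf)3/H2O2 epoxidation of simple chalcones, chiral Lewis acid activation of chelating 2'-hydroxychalcones, and the Algar–Flynn–Oyamada or acid-mediated closure of 2'-hydroxychalcone epoxides to trans-dihydroflavonols.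

Step 3
Reactants: 5 (2R,3R)-7-(benzyloxy)-3-hydroxy-2-[3,4,5-tris(benzyloxy)phenyl]chroman-4-one
Product: 6 (+)-dihydrorobinetin, (2R,3R)-3,7-dihydroxy-2-(3,4,5-trihydroxyphenyl)chroman-4-one
Conditions: H2 (1 atm), 10% Pd/C, EtOAc/MeOH (1:1), rt, 6 h
Reagents that add atoms: none
Why: Heterogeneous hydrogenolysis of the four aryl benzyl ethers, in which the C4 ketone (a vinylogous ester of the 7-oxygenated ring A) and the cyclic C2–O1 ether are not reduced under neutral conditions at 1 atm, so C2 and C3 are untouched.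

Step 4
Reactants: 6 (+)-dihydrorobinetin; 7 (+)-gallocatechin, (2R,3S)-2-(3,4,5-trihydroxyphenyl)chromane-3,5,7-triol
Product: 9 robinetinidol-(4alpha,8)-gallocatechin, via leucorobinetinidin 8 (not isolated)
Conditions: NaBH4 (3 equiv), EtOH, 0 °C to rt, N2, 2 h; aq HCl to pH 5 (excess hydride destroyed); then 7 (3 equiv), aq HCl to 0.1 M, rt, 18 h; Sephadex LH-20 (EtOH)
Reagents that add atoms: none
Why: NaBH4 reduces the ketone to the 2,3-trans-3,4-trans diol 8 (its C4 configuration is of no consequence), and in dilute acid 8 ionises to the C4 benzylic cation stabilised by O1 and the para 7-OH, which alkylates the phloroglucinol-type ring of 7 at its most nucleophilic position C8, mainly from the face anti to the 3-OH (biomimetic flavan-3,4-diol/flavan-3-ol condensation, a Friedel–Crafts alkylation), so C4 is set as S (4alpha, 3,4-trans) under control of C3, and the minor 4beta and C6-linked isomers are removed by chromatography.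

## Compound list

1 | 1-[4-(benzyloxy)-2-hydroxyphenyl]ethan-1-one | CC(=O)c1ccc(OCc2ccccc2)cc1O | starting material
2 | 3,4,5-tris(benzyloxy)benzaldehyde | O=Cc1cc(OCc2ccccc2)c(OCc2ccccc2)c(OCc2ccccc2)c1 | starting material
3 | (E)-1-[4-(benzyloxy)-2-hydroxyphenyl]-3-[3,4,5-tris(benzyloxy)phenyl]prop-2-en-1-one | O=C(/C=C/c1cc(OCc2ccccc2)c(OCc2ccccc2)c(OCc2ccccc2)c1)c1ccc(OCc2ccccc2)cc1O | intermediate
4 | [(2R,3S)-3-[3,4,5-tris(benzyloxy)phenyl]oxiran-2-yl][4-(benzyloxy)-2-hydroxyphenyl]methanone, the (αR,βS)-trans-epoxyketone formed in the flask | O=C(c1ccc(OCc2ccccc2)cc1O)[C@@H]1O[C@H]1c1cc(OCc2ccccc2)c(OCc2ccccc2)c(OCc2ccccc2)c1 | intermediate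
5 | (2R,3R)-7-(benzyloxy)-3-hydroxy-2-[3,4,5-tris(benzyloxy)phenyl]chroman-4-one (2,3-trans) | C(c1ccccc1)Oc1ccc2c(c1)O[C@H](c1cc(OCc3ccccc3)c(OCc3ccccc3)c(OCc3ccccc3)c1)[C@@H](O)C2=O | intermediate
6 | (+)-dihydrorobinetin, (2R,3R)-3,7-dihydroxy-2-(3,4,5-trihydroxyphenyl)chroman-4-one | Oc1ccc2c(c1)O[C@H](c1cc(O)c(O)c(O)c1)[C@@H](O)C2=O | intermediate
7 | (+)-gallocatechin, (2R,3S)-2-(3,4,5-trihydroxyphenyl)chromane-3,5,7-triol | Oc1cc(O)c2c(c1)O[C@H](c1cc(O)c(O)c(O)c1)[C@@H](O)C2 | starting material
8 | (+)-leucorobinetinidin, (2R,3S,4R)-2-(3,4,5-trihydroxyphenyl)chromane-3,4,7-triol (2,3-trans-3,4-trans), formed in the flask | Oc1ccc2c(c1)O[C@H](c1cc(O)c(O)c(O)c1)[C@@H](O)[C@@H]2O | intermediate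
9 | robinetinidol-(4alpha,8)-gallocatechin; upper unit 2R,3S,4S, lower unit 2R,3S | Oc1ccc2c(c1)O[C@H](c1cc(O)c(O)c(O)c1)[C@@H](O)[C@@H]2c1c(O)cc(O)c2c1O[C@H](c1cc(O)c(O)c(O)c1)[C@@H](O)C2 | target

## Step count and risks

Total steps: 4. Longest linear sequence: 4 (1 → 3 → 5 → 6 → 9); compound 7 is bought.

Most likely to fail, step 2 (the proposed new cascade). The free phenol may slow the epoxidation, the enantioselectivity is untested, and a Lewis-acid-induced aroyl shift of the epoxide (the isoflavone pathway) could compete with ring closure. The fallback uses known chemistry; it sets out from 3 and comes back at 5. The 2'-OH of 3 is alkylated with MOMCl (NaH, DMF, 0 °C) to the 2'-O-methoxymethyl chalcone F1. Juliá–Colonna epoxidation (poly-L-leucine, urea–H2O2, DBU, THF, rt) gives the (αR,βS)-epoxide F2, the sense known for chalcones with the L-polypeptide. HCl in MeOH/THF at 50 °C removes the methoxymethyl group, and the freed phenol closes ring C at Cβ to give 5, whose enantiomeric purity is raised by recrystallisation.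

Second, step 4 (reduction/condensation in one flask). The free-phenol condensation is expected to give 9 in only about 25–30% yield, beside the 4beta and C6-linked isomers and some triflavanoids. The fallback replaces it with a fully protected Lewis acid coupling; it sets out from 5 and 7 and comes back at 9. NaBH4 (THF/MeOH, 0 °C) reduces 5 to tetra-O-benzyl-leucorobinetinidin F3. The five phenols of 7 are benzylated (BnBr, K2CO3, DMF) to penta-O-benzylgallocatechin F4. TMSOTf in CH2Cl2 at −78 °C with F4 in excess (3 equiv) joins C4 of F3 to C8 of F4, where the protected nucleophile reacts at C8 only and the low temperature favours the 3,4-trans product, giving the nona-O-benzyl biflavanoid F5. Hydrogenolysis (H2, Pd(OH)2/C, THF/MeOH/H2O) gives 9.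

Third, step 1 (Claisen–Schmidt condensation). The poorly soluble benzyl ethers and the deactivated phenoxide enolate can stall the reaction, and flavanone can form on work-up; step 3 is judged the safest step. The fallback replaces the aldol by a Wittig olefination; it sets out from 1 and comes back at 3. Bromination of 1 with CuBr2 (EtOAc/CHCl3, reflux) gives the α-bromoketone F6. PPh3 (toluene, rt) gives the phosphonium bromide F7. Aqueous K2CO3/CH2Cl2 gives the stabilised acyl ylide F8, which reacts with 2 in toluene at reflux to give the E-chalcone 3.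

## Further compounds

F1 | step 2 | (E)-1-[4-(benzyloxy)-2-(methoxymethoxy)phenyl]-3-[3,4,5-tris(benzyloxy)phenyl]prop-2-en-1-one | COCOc1cc(OCc2ccccc2)ccc1C(=O)/C=C/c1cc(OCc2ccccc2)c(OCc2ccccc2)c(OCc2ccccc2)c1
F2 | step 2 | [(2R,3S)-3-[3,4,5-tris(benzyloxy)phenyl]oxiran-2-yl][4-(benzyloxy)-2-(methoxymethoxy)phenyl]methanone | COCOc1cc(OCc2ccccc2)ccc1C(=O)[C@@H]1O[C@H]1c1cc(OCc2ccccc2)c(OCc2ccccc2)c(OCc2ccccc2)c1
F3 | step 4 | (2R,3S,4R)-7-(benzyloxy)-2-[3,4,5-tris(benzyloxy)phenyl]chromane-3,4-diol | C(c1ccccc1)Oc1ccc2c(c1)O[C@H](c1cc(OCc3ccccc3)c(OCc3ccccc3)c(OCc3ccccc3)c1)[C@@H](O)[C@@H]2O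
F4 | step 4 | (2R,3S)-5,7-bis(benzyloxy)-2-[3,4,5-tris(benzyloxy)phenyl]chroman-3-ol | C(c1ccccc1)Oc1cc(OCc3ccccc3)c2c(c1)O[C@H](c1cc(OCc3ccccc3)c(OCc3ccccc3)c(OCc3ccccc3)c1)[C@@H](O)C2
F5 | step 4 | 7,3',4',5'-tetra-O-benzylrobinetinidol-(4alpha,8)-5,7,3',4',5'-penta-O-benzylgallocatechin | C(c1ccccc1)Oc1ccc2c(c1)O[C@H](c1cc(OCc3ccccc3)c(OCc3ccccc3)c(OCc3ccccc3)c1)[C@@H](O)[C@@H]2c1c(OCc3ccccc3)cc(OCc3ccccc3)c2c1O[C@H](c1cc(OCc3ccccc3)c(OCc3ccccc3)c(OCc3ccccc3)c1)[C@@H](O)C2
F6 | step 1 | 2-bromo-1-[4-(benzyloxy)-2-hydroxyphenyl]ethan-1-one | O=C(CBr)c1ccc(OCc2ccccc2)cc1O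
F7 | step 1 | {2-[4-(benzyloxy)-2-hydroxyphenyl]-2-oxoethyl}(triphenyl)phosphonium bromide | O=C(C[P+](c1ccccc1)(c1ccccc1)c1ccccc1)c1ccc(OCc2ccccc2)cc1O.[Br-]
F8 | step 1 | 1-[4-(benzyloxy)-2-hydroxyphenyl]-2-(triphenyl-lambda5-phosphanylidene)ethan-1-one | O=C(C=P(c1ccccc1)(c1ccccc1)c1ccccc1)c1ccc(OCc2ccccc2)cc1O
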